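Eta, gamma and beta are the flasks you are asked about. You can keep their books as a ledger of the substrate, the limiting reagent against 2.00 equiv of partner, but the ledger opens with the catalyst.

| flask | substrate | partner | free catalyst | impurity | temperature | remark | time |
|---|---|---|---|---|---|---|---|
| dawn | 0.20 M | 2 equiv | 0.12 mol% | 0.14 mM | 95 °C | run made earlier |  |
| summer | 0.20 M | 2 equiv | 0.5 mol% | 0.14 mM | 106 °C | run made earlier |  |
| spring | 0.40 M | 2 equiv | 0.25 mol% | 0.14 mM | 95 °C | run made earlier |  |
| eta | 0.20 M | 2.00 equiv | 0.25 mol% | 0.14 mM | 110 °C |  | 40 min |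
| gamma | 0.20 M | 2.00 equiv | 0.25 mol% | 0.14 mM |  | at 110 °C until 8.0 min, from then on at 90 °C | 40 min |
| beta | 0.20 M | 2.00 equiv | 0.25 mol% | 0.14 mM | 90 °C |  | 40 min |

| run | time / min | product / % | substrate / % |
|---|---|---|---|
| dawn | 6.00 | 0 | 96.2 |
| dawn | 12.0 | 0 | 90.3 |
| dawn | 25.0 | 1.4 | 82.5 |
| dawn | 40.0 | 1.7 | 72.7 |
| dawn | 80.0 | 6.2 | 52.5 |
| summer | 4.00 | 5.3 | 64.0 |
| summer | 10.0 | 19.0 | 34.1 |
| summer | 20.0 | 44.2 | 13.6 |
| summer | 30.0 | 63.8 | 4.9 |
| summer | 40.0 | 75.1 | 0.6 |
| spring | 6.00 | 6.6 | 67.1 |
| spring | 12.0 | 21.1 | 41.7 |
| spring | 25.0 | 51.6 | 18.1 |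
| spring | 40.0 | 72.1 | 5.5 |
| spring | 80.0 | 94.6 | 1.8 |

(each reading ± 1 percentage point)



- the flask with the highest amount of product, in percent of the substrate charged ("all alike" if they lie within 1.5 percentage points) (eta / gamma / beta / all alike)
- final product, as a percentage of the substrate charged, in eta
- final product, as a percentage of the substrate charged, in gamma
- final product, as a percentage of the substrate charged, in beta

The first entry is a debit. Eta is charged with 0.500 mM of free catalyst and 0.14 mM of impurity. Suppose each impurity takes one catalyst for good: 0.360 mM remains, and 72.0% is the working share, the part of the catalyst charge left after subtracting the impurity mole for mole.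

You can test that on the earlier runs. Read as first order, the substrate falls at 0.00797 min⁻¹ in dawn and 0.0684 min⁻¹ in spring, both at 95 °C, a ratio of 8.58. The charged catalyst differs by a factor of 4.17, and the rate ratio is larger than that. The catalyst left after the debit, 0.100 mM against 0.860 mM, differs by 8.60, which is about the same as the rate ratio.

Now the substrate entry, by my own reckoning. Summer reads 0.0998 min⁻¹ at 106 °C, and per working catalyst that is 1.46 times dawn. Carrying this step on to 110 °C and scaling to eta's 0.360 mM, I get 0.0479 min⁻¹. As a rough estimate of mine, then, eta keeps about 14.7% of its substrate at 40 min, and about 85.3% has moved on.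

Those moles do not go straight to product. At 10.0 min the summer run shows 34.1% substrate and 19.0% product, with 46.9% in neither column. The last spring reading sums to 96.4%, so the books close later, through an intermediate.

The forecast agrees that “the impurity poisons catalyst one-for-one”. It names eta as highest, with 47% product in eta, 19% in gamma and 13% in beta.

The flasks give 44.3% in eta, 20.8% in gamma and 14.9% in beta, so eta holds most.

    partner + free catalyst + intermediate → free catalyst + product (k = 1.53 M⁻² s⁻¹, Ea = 52.0 kJ mol⁻¹)
    substrate + free catalyst → free catalyst + intermediate (k = 1.08 M⁻¹ s⁻¹, Ea = 47.0 kJ mol⁻¹)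
    free catalyst + impurity → spent catalyst (k = 1740 M⁻¹ s⁻¹, Ea = 48.0 kJ mol⁻¹)
    (constants at 90 °C)

At 40.0 min eta stands at 72.0% free catalyst and 28.0% spent, beside the working share of 72.0%. At that time substrate has a half-life of 13 min in eta, shorter than the 27 min of the intermediate. Eta then holds 43.5% as intermediate beside 44.3% product. A neighbour of eta charged with 0.34 M of substrate has a working share of 83.5%. That flask shows 83.5% free catalyst and 85.8% product.

The data are simulated for substances that don't exist; the scatter is artificial.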